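**Plan**
Retrosynthesis: after loss of four aryl silyl groups, the pendant 4-hydroxy-2-pyranone is cut at its lactone bond O1'–C2' and at C5'–C6'. This leads back to a C3 aldehyde and a dioxinone dienol ether.
The central 2-pyranone of the furo[3,2-c]pyran-4-one is then cut at C6–C7 and at O5–C4.
Enabling feature: C4, C3a, C7a and C7 together with O1 make up a 2-methyl-4,5-dihydrofuran-3-carboxylate. This is a cyclic β-alkoxycrotonate whose acidic γ-methyl carbon (C7) is held cis to the ester (C4), and C6 is simply a cinnamoyl carbonyl carbon.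
The dihydrofuran is opened at O1–C2 to a donor–acceptor cyclopropane. That cyclopropane is built from a protected caffeic aldehyde and methyl 2-bromoacetoacetate (C3–C3a kept, C2–C3a temporary); one cinnamoyl Weinreb amide supplies both the enal and the acyl donor.
Forward ring order: cyclopropane, dihydrofuran, central 2-pyranone, pendant 2-pyranone.
Stereochemistry: C3 is set by an (R)-diarylprolinol silyl ether catalyst in the cyclopropanation and is not touched afterwards. C2 is re-formed trans to it in the ring expansion.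

Key step: step 8

Assumption: the SMILES is read as the (2R,3R)-trans isomer, and the sense of induction in step 5 follows the usual steric-shielding model of diarylprolinol silyl ethers, which calls for the R catalyst.
Notation: TBS = tert-butyldimethylsilyl. Furo[3,2-c]pyran-4-one numbering is also used for the atoms of 10–13: O1, C2 (ArCH), C3 (acetal-bearing CH), C3a (ester-bearing sp2 carbon), C4 (ester carbonyl), C7a (O-bearing sp2 carbon), C7 (methyl carbon).

Step 1
Reactants: 1 3,4-dihydroxybenzaldehyde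
Product: 2 3,4-bis(tert-butyldimethylsilyloxy)benzaldehyde
Conditions: TBSCl (2.4 equiv), imidazole, DMF, rt
Reagents that add atoms: tert-butyldimethylsilyl chloride, CC(C)(C)[Si](C)(C)Cl
Why: Imidazole-promoted O-silylation of phenols is routine, and aryl TBS ethers should withstand the amide base at −78 °C, the later Lewis and Brønsted acids and 110 °C, yet leave under buffered fluoride at the end.

Step 2
Reactants: 2 3,4-bis(tert-butyldimethylsilyloxy)benzaldehyde; 3 diethyl {2-[methoxy(methyl)amino]-2-oxoethyl}phosphonate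
Product: 4 (E)-3-[3,4-bis(TBSO)phenyl]-N-methoxy-N-methylprop-2-enamide
Conditions: LiCl, iPr2NEt, MeCN, rt
Reagents that add atoms: none
Why: Horner–Wadsworth–Emmons olefination under LiCl/amine (Masamune–Roush) conditions should give the E-enamide, and the weak base should leave the silyl ethers of this para-formyl phenol untouched.

Step 3
Reactants: 4 (E)-3-[3,4-bis(TBSO)phenyl]-N-methoxy-N-methylprop-2-enamide (one portion)
Product: 5 (E)-3-[3,4-bis(TBSO)phenyl]prop-2-enal
Conditions: iBu2AlH, THF, −78 °C; aq. potassium sodium tartrate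
Reagents that add atoms: none
Why: In this Weinreb amide reduction, hydride adds once and the aluminium-chelated hemiaminal persists until the quench, so the enal should form without over-reduction or 1,4-reduction.

Step 4
Reactants: 6 methyl acetoacetate
Product: 7 methyl 2-bromo-3-oxobutanoate
Conditions: NBS, NH4OAc (10 mol %), Et2O, rt
Reagents that add atoms: N-bromosuccinimide, O=C1CCC(=O)N1Br
Why: Electrophilic α-bromination of the β-keto ester enol should stop at the monobromide on the doubly activated carbon, and the product is used freshly made.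

Step 5
Reactants: 5 (E)-3-[3,4-bis(TBSO)phenyl]prop-2-enal; 7 methyl 2-bromo-3-oxobutanoate
Product: 8 methyl (2R,3S)-1-acetyl-2-[3,4-bis(TBSO)phenyl]-3-formylcyclopropane-1-carboxylate (aryl and formyl trans, both C1 epimers)
Conditions: (R)-2-[diphenyl(trimethylsilyloxy)methyl]pyrrolidine (20 mol %), 2,6-lutidine (1.1 equiv), CH2Cl2, 0 °C → rt
Reagents that add atoms: none
Why: This is an organocatalytic Michael-initiated ring closure (iminium then enamine activation), known for enals and 2-bromo-β-keto esters: in the E,s-trans iminium ion the CPh2(OTMS) group of the R catalyst covers the Si face of Cβ, the bromo enolate adds to the Re face, and the enamine carbon then displaces bromide on the same side to place formyl trans to aryl, while the C1 configuration is irrelevant because C1 becomes sp2 in step 7.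

Step 6
Reactants: 8 methyl (2R,3S)-1-acetyl-2-[3,4-bis(TBSO)phenyl]-3-formylcyclopropane-1-carboxylate
Product: 9 methyl (2R,3S)-1-acetyl-2-[3,4-bis(TBSO)phenyl]-3-(dimethoxymethyl)cyclopropane-1-carboxylate (both C1 epimers)
Conditions: HC(OMe)3, PPTS (10 mol %), MeOH–CH2Cl2 (1:4), rt
Reagents that add atoms: trimethyl orthoformate, COC(OC)OC
Why: Acid-catalysed acetalisation with orthoformate as dehydrating agent should take the aldehyde in preference to the hindered methyl ketone, and because a cyclopropanecarbaldehyde resists enolisation the formyl-bearing stereocentre passes unchanged into a group that no longer acidifies its hydrogen.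

Step 7
Reactants: 9 methyl (2R,3S)-1-acetyl-2-[3,4-bis(TBSO)phenyl]-3-(dimethoxymethyl)cyclopropane-1-carboxylate
Product: 10 methyl (4R,5R)-5-[3,4-bis(TBSO)phenyl]-4-(dimethoxymethyl)-2-methyl-4,5-dihydrofuran-3-carboxylate (trans)
Conditions: Yb(OTf)3 (10 mol %), 4 Å MS, CH2Cl2, 0 °C → rt
Reagents that add atoms: none
Why: In this Cloke–Wilson rearrangement of a donor–acceptor cyclopropyl ketone, chelation of the β-keto ester heterolyses the C1–C2 bond, the dioxygenated arene stabilises the benzylic cation, and the ketone enolate oxygen closes the five-membered ring anti to the dimethoxymethyl group, so the untouched acetal-bearing centre (C4 of the dihydrofuran) dictates the trans C5 centre under reversible conditions and both C1 epimers converge on one product.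

Step 8
Reactants: 10 methyl (4R,5R)-5-[3,4-bis(TBSO)phenyl]-4-(dimethoxymethyl)-2-methyl-4,5-dihydrofuran-3-carboxylate; 4 (E)-3-[3,4-bis(TBSO)phenyl]-N-methoxy-N-methylprop-2-enamide (second portion)
Product: 14 (2R,3R)-2-[3,4-bis(TBSO)phenyl]-6-{(E)-2-[3,4-bis(TBSO)phenyl]ethenyl}-3-(dimethoxymethyl)-2,3-dihydro-4H-furo[3,2-c]pyran-4-one, via lithium dienolate 11 (not isolated), via tetrahedral lithium adduct 12 (not isolated), via keto ester 13 (not isolated)
Conditions: LDA (1.1 equiv), THF, −78 °C; 4, −78 → −20 °C; AcOH, −78 °C, aqueous wash; crude 13, CSA (10 mol %), 4 Å MS, toluene, 50 °C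
Reagents that add atoms: none
Why: LDA takes a proton from C7, the γ-carbon of the cyclic β-alkoxycrotonate, to give dienolate 11, whose γ-terminus adds to the carbonyl group of 4; the chelated adduct 12 lasts until the acetic acid quench, which releases the largely enolised ketone 13 and so establishes C6–C7. Catalytic CSA then protonates the electron-rich ester carbonyl C4, and the C6 enol oxygen adds to it and expels methanol, a 6-exo-trig addition–elimination that forms O5–C4 and closes the 2-pyranone. The closest known chemistry is the vinylogous Claisen acylation of 3-alkoxycrotonate dienolates followed by lactonisation to 4-alkoxy-6-substituted 2-pyranones. No stereocentre is created, and because C3 carries an acetal rather than a carbonyl group its hydrogen is not acidic, so neither epimerisation nor β-elimination of O1 can begin under the base. The fully substituted C3a secures γ- over α-acylation, the Weinreb amide with its β-carbon deactivated by the electron-rich arene secures carbonyl over conjugate attack, and the persistence of 12 prevents double addition. The five-membered ring fixes C7 and the ester cis on the C3a=C7a double bond, which is the geometry the lactonisation needs.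

Step 9
Reactants: 14 (2R,3R)-furopyranone dimethyl acetal
Product: 15 (2R,3R)-2-[3,4-bis(TBSO)phenyl]-6-{(E)-2-[3,4-bis(TBSO)phenyl]ethenyl}-4-oxo-2,3-dihydro-4H-furo[3,2-c]pyran-3-carbaldehyde
Conditions: TFA–H2O (9:1), CH2Cl2, 0 °C; toluene azeotrope, used crude
Reagents that add atoms: water, O
Why: In this acetal hydrolysis the phenolic TBS ethers are far more acid-stable than an aliphatic dimethyl acetal, and the base-free isolation avoids enolisation of the aldehyde, whose C3 epimer would in any case be the less stable cis isomer.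

Step 10
Reactants: 16 2,2,6-trimethyl-4H-1,3-dioxin-4-one
Product: 18 [(2,2-dimethyl-6-methylidene-6H-1,3-dioxin-4-yl)oxy]trimethylsilane, via dioxinone lithium dienolate 17 (not isolated)
Conditions: LDA, THF, −78 °C; TMSCl, −78 °C → rt
Reagents that add atoms: chlorotrimethylsilane, C[Si](C)(C)Cl
Why: Kinetic γ-deprotonation of the dioxinone followed by O-silylation is the standard preparation of this silyl dienol ether.

Step 11
Reactants: 15 (2R,3R)-furopyranone-3-carbaldehyde; 18 [(2,2-dimethyl-6-methylidene-6H-1,3-dioxin-4-yl)oxy]trimethylsilane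
Product: 19 6-{2-hydroxy-2-[(2R,3S)-2-[3,4-bis(TBSO)phenyl]-6-{(E)-2-[3,4-bis(TBSO)phenyl]ethenyl}-4-oxo-2,3-dihydro-4H-furo[3,2-c]pyran-3-yl]ethyl}-2,2-dimethyl-4H-1,3-dioxin-4-one (carbinol epimers; ring configuration as in 15, the C3 descriptor changes by priority only)
Conditions: BF3·OEt2 (2.5 equiv), 18 (2.5 equiv), CH2Cl2, −78 °C
Reagents that add atoms: none
Why: In this vinylogous Mukaiyama aldol addition the dienol ether attacks the BF3-activated aldehyde through its γ-methylene carbon under non-basic conditions at −78 °C, so C3 should not enolise, and the new carbinol centre may form as a mixture because step 12 removes it.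

Step 12
Reactants: 19 δ-hydroxy dioxinone (carbinol epimers)
Product: 20 6-{2-oxo-2-[(2R,3R)-2-[3,4-bis(TBSO)phenyl]-6-{(E)-2-[3,4-bis(TBSO)phenyl]ethenyl}-4-oxo-2,3-dihydro-4H-furo[3,2-c]pyran-3-yl]ethyl}-2,2-dimethyl-4H-1,3-dioxin-4-one
Conditions: Dess–Martin periodinane, CH2Cl2, 0 °C → rt
Reagents that add atoms: none
Why: Dess–Martin oxidation of dioxinone aldol adducts to keto dioxinones is well established, and it runs under mildly acidic, base-free conditions that leave C3–H, the styrene and the silyl ethers alone.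

Step 13
Reactants: 20 keto dioxinone
Product: 22 (2R,3R)-2-[3,4-bis(TBSO)phenyl]-6-{(E)-2-[3,4-bis(TBSO)phenyl]ethenyl}-3-(4-hydroxy-2-oxo-2H-pyran-6-yl)-2,3-dihydro-4H-furo[3,2-c]pyran-4-one, via acylketene 21 (not isolated)
Conditions: toluene, 110 °C
Reagents that add atoms: none
Why: Thermal retro-hetero-Diels–Alder loss of acetone gives an acylketene, which the enol oxygen of the neighbouring ketone (enolised towards the CH2 group, not C3) captures to close the 4-hydroxy-2-pyranone under neutral conditions.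

Step 14
Reactants: 22 tetrakis-TBS ether of the target
Product: 23 (2R,3R)-2-(3,4-dihydroxyphenyl)-6-[(E)-2-(3,4-dihydroxyphenyl)ethenyl]-3-(4-hydroxy-2-oxo-2H-pyran-6-yl)-2,3-dihydro-4H-furo[3,2-c]pyran-4-one (target)
Conditions: Et3N·3HF, THF, 0 °C → rt, argon
Reagents that add atoms: none
Why: Fluoride-mediated desilylation in a slightly acidic medium should free the four phenols without generating phenoxides, so opening of the benzylic C2–O1 bond, C3 deprotonation and catechol autoxidation should all be suppressed.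

**Compound list**
1 | 3,4-dihydroxybenzaldehyde | O=Cc1ccc(O)c(O)c1 | starting material
2 | 3,4-bis(tert-butyldimethylsilyloxy)benzaldehyde | O=Cc1ccc(O[Si](C)(C)C(C)(C)C)c(O[Si](C)(C)C(C)(C)C)c1 | intermediate
3 | diethyl {2-[methoxy(methyl)amino]-2-oxoethyl}phosphonate | CCOP(=O)(CC(=O)N(C)OC)OCC | starting material
4 | (E)-3-[3,4-bis(TBSO)phenyl]-N-methoxy-N-methylprop-2-enamide | CON(C)C(=O)/C=C/c1ccc(O[Si](C)(C)C(C)(C)C)c(O[Si](C)(C)C(C)(C)C)c1 | intermediate
5 | (E)-3-[3,4-bis(TBSO)phenyl]prop-2-enal | O=C/C=C/c1ccc(O[Si](C)(C)C(C)(C)C)c(O[Si](C)(C)C(C)(C)C)c1 | intermediate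
6 | methyl acetoacetate | COC(=O)CC(C)=O | starting material
7 | methyl 2-bromo-3-oxobutanoate | COC(=O)C(Br)C(C)=O | intermediate
8 | methyl (2R,3S)-1-acetyl-2-[3,4-bis(TBSO)phenyl]-3-formylcyclopropane-1-carboxylate, C1 epimers | O=C[C@@H]1C(C(C)=O)(C(=O)OC)[C@H]1c1ccc(O[Si](C)(C)C(C)(C)C)c(O[Si](C)(C)C(C)(C)C)c1 | intermediate
9 | methyl (2R,3S)-1-acetyl-2-[3,4-bis(TBSO)phenyl]-3-(dimethoxymethyl)cyclopropane-1-carboxylate, C1 epimers | COC(OC)[C@@H]1C(C(C)=O)(C(=O)OC)[C@H]1c1ccc(O[Si](C)(C)C(C)(C)C)c(O[Si](C)(C)C(C)(C)C)c1 | intermediate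
10 | methyl (4R,5R)-5-[3,4-bis(TBSO)phenyl]-4-(dimethoxymethyl)-2-methyl-4,5-dihydrofuran-3-carboxylate | COC(OC)[C@@H]1C(C(=O)OC)=C(C)O[C@H]1c1ccc(O[Si](C)(C)C(C)(C)C)c(O[Si](C)(C)C(C)(C)C)c1 | intermediate
11 | lithium dienolate of 10 (2-methylidene ketene acetal form) | COC(OC)[C@@H]1C(=C([O-])OC)C(=C)O[C@H]1c1ccc(O[Si](C)(C)C(C)(C)C)c(O[Si](C)(C)C(C)(C)C)c1.[Li+] | intermediate
12 | lithium alkoxide adduct of 11 and 4 at C6 (hemiaminal carbon unassigned) | COC(OC)[C@@H]1C(C(=O)OC)=C(CC([O-])(/C=C/c2ccc(O[Si](C)(C)C(C)(C)C)c(O[Si](C)(C)C(C)(C)C)c2)N(C)OC)O[C@H]1c1ccc(O[Si](C)(C)C(C)(C)C)c(O[Si](C)(C)C(C)(C)C)c1.[Li+] | intermediate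
13 | methyl (4R,5R)-5-[3,4-bis(TBSO)phenyl]-2-{(E)-4-[3,4-bis(TBSO)phenyl]-2-oxobut-3-enyl}-4-(dimethoxymethyl)-4,5-dihydrofuran-3-carboxylate | COC(OC)[C@@H]1C(C(=O)OC)=C(CC(=O)/C=C/c2ccc(O[Si](C)(C)C(C)(C)C)c(O[Si](C)(C)C(C)(C)C)c2)O[C@H]1c1ccc(O[Si](C)(C)C(C)(C)C)c(O[Si](C)(C)C(C)(C)C)c1 | intermediate
14 | (2R,3R)-2-[3,4-bis(TBSO)phenyl]-6-{(E)-2-[3,4-bis(TBSO)phenyl]ethenyl}-3-(dimethoxymethyl)-2,3-dihydro-4H-furo[3,2-c]pyran-4-one | COC(OC)[C@@H]1c2c(cc(/C=C/c3ccc(O[Si](C)(C)C(C)(C)C)c(O[Si](C)(C)C(C)(C)C)c3)oc2=O)O[C@H]1c1ccc(O[Si](C)(C)C(C)(C)C)c(O[Si](C)(C)C(C)(C)C)c1 | intermediate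
15 | (2R,3R)-2-[3,4-bis(TBSO)phenyl]-6-{(E)-2-[3,4-bis(TBSO)phenyl]ethenyl}-4-oxo-2,3-dihydro-4H-furo[3,2-c]pyran-3-carbaldehyde | O=C[C@@H]1c2c(cc(/C=C/c3ccc(O[Si](C)(C)C(C)(C)C)c(O[Si](C)(C)C(C)(C)C)c3)oc2=O)O[C@H]1c1ccc(O[Si](C)(C)C(C)(C)C)c(O[Si](C)(C)C(C)(C)C)c1 | intermediate
16 | 2,2,6-trimethyl-4H-1,3-dioxin-4-one | CC1=CC(=O)OC(C)(C)O1 | starting material
17 | lithium dienolate of 16 | [Li+].[O-]C1=CC(=C)OC(C)(C)O1 | intermediate
18 | [(2,2-dimethyl-6-methylidene-6H-1,3-dioxin-4-yl)oxy]trimethylsilane | C=C1C=C(O[Si](C)(C)C)OC(C)(C)O1 | intermediate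
19 | δ-hydroxy dioxinone, carbinol epimers, ring centres as in 15 | CC1(C)OC(=O)C=C(CC(O)[C@@H]2c3c(cc(/C=C/c4ccc(O[Si](C)(C)C(C)(C)C)c(O[Si](C)(C)C(C)(C)C)c4)oc3=O)O[C@H]2c2ccc(O[Si](C)(C)C(C)(C)C)c(O[Si](C)(C)C(C)(C)C)c2)O1 | intermediate
20 | keto dioxinone, (2R,3R) | CC1(C)OC(=O)C=C(CC(=O)[C@@H]2c3c(cc(/C=C/c4ccc(O[Si](C)(C)C(C)(C)C)c(O[Si](C)(C)C(C)(C)C)c4)oc3=O)O[C@H]2c2ccc(O[Si](C)(C)C(C)(C)C)c(O[Si](C)(C)C(C)(C)C)c2)O1 | intermediate
21 | 3,5-dioxo-5-[(2R,3R)-furopyranon-3-yl]pent-1-en-1-one (acylketene) | O=C=CC(=O)CC(=O)[C@@H]1c2c(cc(/C=C/c3ccc(O[Si](C)(C)C(C)(C)C)c(O[Si](C)(C)C(C)(C)C)c3)oc2=O)O[C@H]1c1ccc(O[Si](C)(C)C(C)(C)C)c(O[Si](C)(C)C(C)(C)C)c1 | intermediate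
22 | (2R,3R)-2-[3,4-bis(TBSO)phenyl]-6-{(E)-2-[3,4-bis(TBSO)phenyl]ethenyl}-3-(4-hydroxy-2-oxo-2H-pyran-6-yl)-2,3-dihydro-4H-furo[3,2-c]pyran-4-one | O=c1cc(O)cc([C@@H]2c3c(cc(/C=C/c4ccc(O[Si](C)(C)C(C)(C)C)c(O[Si](C)(C)C(C)(C)C)c4)oc3=O)O[C@H]2c2ccc(O[Si](C)(C)C(C)(C)C)c(O[Si](C)(C)C(C)(C)C)c2)o1 | intermediate
23 | (2R,3R)-2-(3,4-dihydroxyphenyl)-6-[(E)-2-(3,4-dihydroxyphenyl)ethenyl]-3-(4-hydroxy-2-oxo-2H-pyran-6-yl)-2,3-dihydro-4H-furo[3,2-c]pyran-4-one | O=c1cc(O)cc([C@@H]2c3c(cc(/C=C/c4ccc(O)c(O)c4)oc3=O)O[C@H]2c2ccc(O)c(O)c2)o1 | target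

**Step count**
- Total steps: 14.
- Longest linear sequence: 12 (steps 1, 2, 3, 5, 6, 7, 8, 9, 11, 12, 13, 14).

**Steps most likely to fail**

Step 8. The stabilised dienolate may add too slowly to the deactivated cinnamoyl amide, conjugate addition may intrude, or the acid-catalysed lactonisation may stall or erode the acetal. The fallback lowers the oxidation level of the electrophile while forming the same two bonds. It sets out from 10 (deprotonated to 11 as before) and enal 5. Vinylogous aldol addition at C7, with lactonisation of the resulting alkoxide on warming and a prompt acetic acid quench, should give (2R,3R)-2-[3,4-bis(TBSO)phenyl]-6-{(E)-2-[3,4-bis(TBSO)phenyl]ethenyl}-3-(dimethoxymethyl)-2,3,6,7-tetrahydro-4H-furo[3,2-c]pyran-4-one F1 as C6 epimers. Dehydrogenation across C6–C7 with DDQ in hot dioxane, as practised on 6-styryl-5,6-dihydro-4-alkoxy-2-pyranones, returns to 14.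

Step 7. The Lewis acid may ionise the dimethyl acetal alongside the C1–C2 bond, or the benzylic cation may lose a proton faster than the enolate oxygen closes the ring. The fallback removes the acetal from the ionisation event by inverting the order of events. It sets out from 8, which is ring-expanded as the free aldehyde (Yb(OTf)3 at low temperature or gentle warming in toluene) to methyl (4R,5R)-5-[3,4-bis(TBSO)phenyl]-4-formyl-2-methyl-4,5-dihydrofuran-3-carboxylate F2. This is acetalised at once with HC(OMe)3 and PPTS and rejoins the route at 10, bypassing 9.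

Step 11. Aldehyde 15 is hindered, and its acidic C3–H lies β to the O1 leaving group. If addition is slow, enolisation followed by opening of the dihydrofuran, or C3 epimerisation, may overtake C–C bond formation. The fallback turns the bond formation into an acylation at the acid oxidation level.
- It sets out from 15; Pinnick oxidation (NaClO2, NaH2PO4, 2-methylbut-2-ene) should give (2R,3R)-2-[3,4-bis(TBSO)phenyl]-6-{(E)-2-[3,4-bis(TBSO)phenyl]ethenyl}-4-oxo-2,3-dihydro-4H-furo[3,2-c]pyran-3-carboxylic acid F3.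
- Neutral activation with 1-chloro-N,N,2-trimethylprop-1-en-1-amine gives the corresponding acid chloride F4.
- Uncatalysed condensation with 1-methoxy-1,3-bis(trimethylsilyloxy)buta-1,3-diene in CH2Cl2 (−78 °C → rt) gives methyl 3,5-dioxo-5-[(2R,3R)-furopyranon-3-yl]pentanoate F5.
- Lactonisation of F5 with catalytic DBU in toluene returns to 22, bypassing 18–21.

**Further compounds**
F1 | step 8 | (2R,3R)-2-[3,4-bis(TBSO)phenyl]-6-{(E)-2-[3,4-bis(TBSO)phenyl]ethenyl}-3-(dimethoxymethyl)-2,3,6,7-tetrahydro-4H-furo[3,2-c]pyran-4-one, C6 epimers | COC(OC)[C@@H]1C2=C(CC(/C=C/c3ccc(O[Si](C)(C)C(C)(C)C)c(O[Si](C)(C)C(C)(C)C)c3)OC2=O)O[C@H]1c1ccc(O[Si](C)(C)C(C)(C)C)c(O[Si](C)(C)C(C)(C)C)c1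
F2 | step 7 | methyl (4R,5R)-5-[3,4-bis(TBSO)phenyl]-4-formyl-2-methyl-4,5-dihydrofuran-3-carboxylate | O=C[C@@H]1C(C(=O)OC)=C(C)O[C@H]1c1ccc(O[Si](C)(C)C(C)(C)C)c(O[Si](C)(C)C(C)(C)C)c1
F3 | step 11 | (2R,3R)-2-[3,4-bis(TBSO)phenyl]-6-{(E)-2-[3,4-bis(TBSO)phenyl]ethenyl}-4-oxo-2,3-dihydro-4H-furo[3,2-c]pyran-3-carboxylic acid | OC(=O)[C@@H]1c2c(cc(/C=C/c3ccc(O[Si](C)(C)C(C)(C)C)c(O[Si](C)(C)C(C)(C)C)c3)oc2=O)O[C@H]1c1ccc(O[Si](C)(C)C(C)(C)C)c(O[Si](C)(C)C(C)(C)C)c1
F4 | step 11 | (2R,3R)-2-[3,4-bis(TBSO)phenyl]-6-{(E)-2-[3,4-bis(TBSO)phenyl]ethenyl}-4-oxo-2,3-dihydro-4H-furo[3,2-c]pyran-3-carbonyl chloride | ClC(=O)[C@@H]1c2c(cc(/C=C/c3ccc(O[Si](C)(C)C(C)(C)C)c(O[Si](C)(C)C(C)(C)C)c3)oc2=O)O[C@H]1c1ccc(O[Si](C)(C)C(C)(C)C)c(O[Si](C)(C)C(C)(C)C)c1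
F5 | step 11 | methyl 5-[(2R,3R)-2-[3,4-bis(TBSO)phenyl]-6-{(E)-2-[3,4-bis(TBSO)phenyl]ethenyl}-4-oxo-2,3-dihydro-4H-furo[3,2-c]pyran-3-yl]-3,5-dioxopentanoate | COC(=O)CC(=O)CC(=O)[C@@H]1c2c(cc(/C=C/c3ccc(O[Si](C)(C)C(C)(C)C)c(O[Si](C)(C)C(C)(C)C)c3)oc2=O)O[C@H]1c1ccc(O[Si](C)(C)C(C)(C)C)c(O[Si](C)(C)C(C)(C)C)c1
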